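## Retrosynthetic overview

1. The sulfate esters go on last, onto the C40 tetrol. The C40 chain is cut at C11=C12 and C11'=C12' into two C15 phosphonium salts and the commercial C10 dialdehyde (double Wittig).
2. Each C15 salt comes from a C10 ring aldehyde by way of the C13 enone (HWE, vinyl Grignard, PPh3·HBr).
3. Both ring aldehydes come from one C2-symmetric bis-adduct by periodate cleavage of a tartrate-derived tether; the tartrate carboxyl carbons become C7 and C7'.
4. Both cyclohexane rings are closed at the same time in step 3 by a two-directional Diels–Alder reaction of the tartrate bis(β,β-dimethyl enone) with two molecules of a 2-silyloxy-1,3-pentadiene. No carbocycle is formed afterwards.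
5. Stereocentres: C5 in the cycloaddition (tether control), C4 by Rubottom oxidation, C3 by LiBH(s-Bu)3 reduction, C6 by epimerisation of the aldehyde.

Assumption: the target is taken as drawn, the free bis(hydrogen sulfate), liberated in the last work-up (it is best stored as its disodium salt). Atom labels C1–C6 (ring) and C7 onwards (chain) follow carotenoid numbering.

## Route

Step 1
Reactants: 1 (E)-pent-3-en-2-one
Product: 2 (3E)-2-(triisopropylsilyloxy)penta-1,3-diene
Conditions: TIPSOTf, Et3N, Et2O, 0 °C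
Reagents that add atoms: triisopropylsilyl trifluoromethanesulfonate, CC(C)[Si](C(C)C)(C(C)C)OS(=O)(=O)C(F)(F)F
Why: Soft enolisation (silyl triflate/amine) removes an α'-methyl proton of the enone and gives the cross-conjugated 2-silyloxy diene with the E-alkene untouched.

Step 2
Reactants: 3 trans-N,N,N',N',2,2-hexamethyl-1,3-dioxolane-4,5-dicarboxamide; 4 2-methylprop-1-enylmagnesium bromide
Product: 5 1,1'-[trans-2,2-dimethyl-1,3-dioxolane-4,5-diyl]bis(3-methylbut-2-en-1-one)
Conditions: 4 (4 equiv), THF, −20 °C → rt; aq. NH4Cl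
Reagents that add atoms: none
Why: Grignard acylation of the tertiary amides stops at the chelated tetrahedral magnesium hemiaminal, which collapses to the ketone only on work-up, so no over-addition occurs and the two tartrate centres are kept.

Step 3
Reactants: 5 1,1'-[trans-2,2-dimethyl-1,3-dioxolane-4,5-diyl]bis(3-methylbut-2-en-1-one) (from the enantiomer of 3 that gives the 1S,2S rings of 6); 2 (3E)-2-(triisopropylsilyloxy)penta-1,3-diene
Product: 6 [trans-2,2-dimethyl-1,3-dioxolane-4,5-diyl]bis{[(1S,2S)-2,6,6-trimethyl-4-(triisopropylsilyloxy)cyclohex-3-en-1-yl]methanone}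
Conditions: 2 (4 equiv), Me2AlCl (5 equiv), CH2Cl2, −78 → −30 °C; Et3N then aq. NaHCO3
Reagents that add atoms: none
Why: Proposed new method: a two-directional Lewis-acid-promoted Diels–Alder reaction in which each s-cis enone is held in a five-membered Me2Al chelate between the ketone oxygen and the neighbouring dioxolane oxygen, so the diene adds endo to the face away from the dioxolane ring, its CH2 terminus bonding to the CMe2 carbon (silyloxy and methyl donors reinforce this regiochemistry); by C2 symmetry this gives the same C5 configuration in both rings with C6 cis to it (corrected in step 6), any stereoisomeric bis-adducts are diastereomers and separable on silica, and the closest known reactions are Lewis-acid-promoted cycloadditions of 2-silyloxy dienes with β,β-disubstituted enones and chelation-controlled cycloadditions of α'-oxygenated enones.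

Step 4
Reactants: 6 [trans-2,2-dimethyl-1,3-dioxolane-4,5-diyl]bis{[(1S,2S)-2,6,6-trimethyl-4-(triisopropylsilyloxy)cyclohex-3-en-1-yl]methanone}
Product: 8 [trans-2,2-dimethyl-1,3-dioxolane-4,5-diyl]bis{[(1S,2R,3S)-2,6,6-trimethyl-4-oxo-3-(triisopropylsilyloxy)cyclohexyl]methanone}, via bis(silyloxy epoxide) 7 (not isolated)
Conditions: mCPBA (2.4 equiv), NaHCO3, CH2Cl2, −20 → 0 °C
Reagents that add atoms: 3-chloroperoxybenzoic acid, OOC(=O)c1cccc(Cl)c1
Why: Rubottom oxidation, in which the peracid attacks the nucleophilic C4 of each silyl enol ether on the face opposite the axial C6 acyl group and the C5 methyl (both on the lower face), and 1,4-silyl migration in the opened epoxide leaves O4 silylated, trans to the C5 methyl, next to the C3 ketone.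

Step 5
Reactants: 8 [trans-2,2-dimethyl-1,3-dioxolane-4,5-diyl]bis{[(1S,2R,3S)-2,6,6-trimethyl-4-oxo-3-(triisopropylsilyloxy)cyclohexyl]methanone}
Product: 10 [2,2-dimethyl-1,3-dioxolane-4,5-diyl]bis{[(1S,2R,3S,4R)-4-hydroxy-2,6,6-trimethyl-3-(triisopropylsilyloxy)cyclohexyl]methanol} (dioxolane centres as in 5; carbinol epimers), via diketone diol 9 (not isolated)
Conditions: LiBH(s-Bu)3 (2.5 equiv), THF, −78 °C; then LiAlH4, 0 °C; aq. potassium sodium tartrate (KNaC4H4O6)
Reagents that add atoms: none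
Why: Diastereoselective ketone reduction, in which the bulky borohydride attacks each C3 ketone equatorially, away from the syn-axial C1 methyl (the 3,3,5-trimethylcyclohexanone pattern), and gives the axial 3-OH cis to the 4-silyloxy group, after which LiAlH4 reduces the hindered tether ketones, whose configuration is irrelevant.

Step 6
Reactants: 10 [2,2-dimethyl-1,3-dioxolane-4,5-diyl]bis{[(1S,2R,3S,4R)-4-hydroxy-2,6,6-trimethyl-3-(triisopropylsilyloxy)cyclohexyl]methanol}
Product: 13 (1R,2R,3S,4R)-4-hydroxy-2,6,6-trimethyl-3-(triisopropylsilyloxy)cyclohexane-1-carbaldehyde (2 equiv), via tether tetrol 11 (not isolated), via cis-aldehyde 12 (not isolated)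
Conditions: 80% aq. AcOH, 45 °C; concentrate; NaIO4 (3.3 equiv), THF/pH 7 buffer, 0 °C; then K2CO3, MeOH, rt
Reagents that add atoms: none
Why: Acetal hydrolysis followed by Malaprade glycol cleavage of the freed 1,2,3,4-tetrol releases two ring aldehydes (the ring 3-OH is safe because its neighbour O4 is silylated), and base then equilibrates the α-centre C6 from the axial (cis) to the equatorial (trans) aldehyde.

Step 7
Reactants: 13 (1R,2R,3S,4R)-4-hydroxy-2,6,6-trimethyl-3-(triisopropylsilyloxy)cyclohexane-1-carbaldehyde; 14 dimethyl (2-oxopropyl)phosphonate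
Product: 15 (3E)-4-[(1R,2R,3S,4R)-4-hydroxy-2,6,6-trimethyl-3-(triisopropylsilyloxy)cyclohexyl]but-3-en-2-one
Conditions: LiCl, i-Pr2NEt, MeCN, rt
Reagents that add atoms: none
Why: Horner–Wadsworth–Emmons olefination under Masamune–Roush conditions gives the E-enone (C7=C8) without strong base, so the free 3-OH and the C6 centre are not disturbed.

Step 8
Reactants: 15 (3E)-4-[(1R,2R,3S,4R)-4-hydroxy-2,6,6-trimethyl-3-(triisopropylsilyloxy)cyclohexyl]but-3-en-2-one; 16 vinylmagnesium bromide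
Product: 17 (1E)-1-[(1R,2R,3S,4R)-4-hydroxy-2,6,6-trimethyl-3-(triisopropylsilyloxy)cyclohexyl]-3-methylpenta-1,4-dien-3-ol (C3 epimers of the pentadienol)
Conditions: 16 (3 equiv), THF, −78 → 0 °C
Reagents that add atoms: none
Why: Grignard 1,2-addition to the β-substituted enone gives the tertiary bis-allylic carbinol (the ionone to vinyl-ionol pattern); the new carbinol centre is lost in the next step.

Step 9
Reactants: 17 (1E)-1-[(1R,2R,3S,4R)-4-hydroxy-2,6,6-trimethyl-3-(triisopropylsilyloxy)cyclohexyl]-3-methylpenta-1,4-dien-3-ol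
Product: 18 {(2E,4E)-5-[(1R,2R,3S,4R)-4-hydroxy-2,6,6-trimethyl-3-(triisopropylsilyloxy)cyclohexyl]-3-methylpenta-2,4-dien-1-yl}triphenylphosphonium bromide
Conditions: PPh3·HBr (1.1 equiv), MeOH, rt
Reagents that add atoms: triphenylphosphine hydrobromide, [PH+](c1ccccc1)(c1ccccc1)c1ccccc1.[Br-]
Why: SN1-type ionisation of the tertiary bis-allylic alcohol to a pentadienyl cation and capture by the phosphine at the unhindered terminus (allylic transposition) gives the C15 salt, mainly 9E; any 9Z isomer converges in step 10.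

Step 10
Reactants: 18 {(2E,4E)-5-[(1R,2R,3S,4R)-4-hydroxy-2,6,6-trimethyl-3-(triisopropylsilyloxy)cyclohexyl]-3-methylpenta-2,4-dien-1-yl}triphenylphosphonium bromide (2.2 equiv); 19 (2E,4E,6E)-2,7-dimethylocta-2,4,6-trienedial
Product: 21 (3R,4S,5R,6R,3'R,4'S,5'R,6'R)-4,4'-bis(triisopropylsilyloxy)-5,6,5',6'-tetrahydro-β,β-carotene-3,3'-diol, via phosphonium ylide 20 (not isolated)
Conditions: NaOMe, MeOH/CH2Cl2, 0 °C → rt, argon, dark; then heptane, reflux (Z → E)
Reagents that add atoms: none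
Why: Double Wittig olefination of the C10 dialdehyde with the semi-stabilised allylic ylide builds C11=C12 and C11'=C12', and thermal equilibration converts the unhindered Z isomers to the all-E polyene.

Step 11
Reactants: 21 (3R,4S,5R,6R,3'R,4'S,5'R,6'R)-4,4'-bis(triisopropylsilyloxy)-5,6,5',6'-tetrahydro-β,β-carotene-3,3'-diol
Product: 22 (3R,4S,5R,6R,3'R,4'S,5'R,6'R)-5,6,5',6'-tetrahydro-β,β-carotene-3,3',4,4'-tetrol
Conditions: Bu4NF (4 equiv), THF, rt, argon, dark
Reagents that add atoms: none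
Why: Fluoride-driven silyl ether cleavage frees O4 and O4' under conditions the polyene tolerates.

Step 12
Reactants: 22 (3R,4S,5R,6R,3'R,4'S,5'R,6'R)-5,6,5',6'-tetrahydro-β,β-carotene-3,3',4,4'-tetrol
Product: 24 (3R,4S,5R,6R,3'R,4'S,5'R,6'R)-3,3'-dihydroxy-5,6,5',6'-tetrahydro-β,β-carotene-4,4'-diyl bis(hydrogen sulfate), via bis(dibutylstannylene) acetal 23 (not isolated)
Conditions: Bu2SnO (2.2 equiv), MeOH, reflux, then evaporate; SO3·NMe3 (2.4 equiv), DMF, rt; Dowex 50W (H+ form), MeOH, 0 °C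
Reagents that add atoms: sulfur trioxide–trimethylamine complex, C[N+](C)(C)S(=O)(=O)[O-]
Why: Stannylene-acetal-directed O-sulfation, in which the tin acetal of each cis-diol activates the equatorial O4 over the axial O3 (which is also syn-axial to the C1 methyl), so SO3 is delivered to O4 and O4' only.

## Compound list

1 | (E)-pent-3-en-2-one | C/C=C/C(C)=O | starting material
2 | (3E)-2-(triisopropylsilyloxy)penta-1,3-diene | C=C(O[Si](C(C)C)(C(C)C)C(C)C)/C=C/C | intermediate
3 | trans-N,N,N',N',2,2-hexamethyl-1,3-dioxolane-4,5-dicarboxamide (tartaric acid bis(dimethylamide) acetonide, one enantiomer; tartrate stereocentres left unspecified in the SMILES of 3, 5–11 and F1–F4) | CN(C)C(=O)C1OC(C)(C)OC1C(=O)N(C)C | starting material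
4 | 2-methylprop-1-enylmagnesium bromide | CC(C)=C[Mg]Br | starting material
5 | 1,1'-[trans-2,2-dimethyl-1,3-dioxolane-4,5-diyl]bis(3-methylbut-2-en-1-one) | CC(C)=CC(=O)C1OC(C)(C)OC1C(=O)C=C(C)C | intermediate
6 | [trans-2,2-dimethyl-1,3-dioxolane-4,5-diyl]bis{[(1S,2S)-2,6,6-trimethyl-4-(triisopropylsilyloxy)cyclohex-3-en-1-yl]methanone} (acyl and 2-methyl cis in each ring) | O=C([C@H]1[C@@H](C)C=C(O[Si](C(C)C)(C(C)C)C(C)C)CC1(C)C)C2OC(C)(C)OC2C(=O)[C@H]3[C@@H](C)C=C(O[Si](C(C)C)(C(C)C)C(C)C)CC3(C)C | intermediate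
7 | bis(silyloxy epoxide) of 6: C3–C4 epoxide in each ring, oxygen on the face opposite the C5 methyl (formed in the flask in step 4) | O=C([C@H]1[C@@H](C)[C@@H]2O[C@]2(O[Si](C(C)C)(C(C)C)C(C)C)CC1(C)C)C3OC(C)(C)OC3C(=O)[C@H]4[C@@H](C)[C@@H]5O[C@]5(O[Si](C(C)C)(C(C)C)C(C)C)CC4(C)C | intermediate
8 | [trans-2,2-dimethyl-1,3-dioxolane-4,5-diyl]bis{[(1S,2R,3S)-2,6,6-trimethyl-4-oxo-3-(triisopropylsilyloxy)cyclohexyl]methanone} | O=C([C@H]1[C@@H](C)[C@H](O[Si](C(C)C)(C(C)C)C(C)C)C(=O)CC1(C)C)C2OC(C)(C)OC2C(=O)[C@H]3[C@@H](C)[C@H](O[Si](C(C)C)(C(C)C)C(C)C)C(=O)CC3(C)C | intermediate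
9 | [trans-2,2-dimethyl-1,3-dioxolane-4,5-diyl]bis{[(1S,2R,3S,4R)-4-hydroxy-2,6,6-trimethyl-3-(triisopropylsilyloxy)cyclohexyl]methanone} (formed in the flask in step 5) | O=C([C@H]1[C@@H](C)[C@H](O[Si](C(C)C)(C(C)C)C(C)C)[C@H](O)CC1(C)C)C2OC(C)(C)OC2C(=O)[C@H]3[C@@H](C)[C@H](O[Si](C(C)C)(C(C)C)C(C)C)[C@H](O)CC3(C)C | intermediate
10 | [2,2-dimethyl-1,3-dioxolane-4,5-diyl]bis{[(1S,2R,3S,4R)-4-hydroxy-2,6,6-trimethyl-3-(triisopropylsilyloxy)cyclohexyl]methanol} (dioxolane centres as in 5; carbinol epimers) | OC([C@H]1[C@@H](C)[C@H](O[Si](C(C)C)(C(C)C)C(C)C)[C@H](O)CC1(C)C)C2OC(C)(C)OC2C(O)[C@H]3[C@@H](C)[C@H](O[Si](C(C)C)(C(C)C)C(C)C)[C@H](O)CC3(C)C | intermediate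
11 | 1,4-bis[(1S,2R,3S,4R)-4-hydroxy-2,6,6-trimethyl-3-(triisopropylsilyloxy)cyclohexyl]butane-1,2,3,4-tetrol (2,3-threo from tartrate; C1/C4 epimers; formed in the flask in step 6) | OC([C@H]1[C@@H](C)[C@H](O[Si](C(C)C)(C(C)C)C(C)C)[C@H](O)CC1(C)C)C(O)C(O)C(O)[C@H]2[C@@H](C)[C@H](O[Si](C(C)C)(C(C)C)C(C)C)[C@H](O)CC2(C)C | intermediate
12 | (1S,2R,3S,4R)-4-hydroxy-2,6,6-trimethyl-3-(triisopropylsilyloxy)cyclohexane-1-carbaldehyde (CHO cis to 2-methyl; formed in the flask in step 6) | O=C[C@H]1[C@@H](C)[C@H](O[Si](C(C)C)(C(C)C)C(C)C)[C@H](O)CC1(C)C | intermediate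
13 | (1R,2R,3S,4R)-4-hydroxy-2,6,6-trimethyl-3-(triisopropylsilyloxy)cyclohexane-1-carbaldehyde (CHO trans to 2-methyl) | O=C[C@@H]1[C@@H](C)[C@H](O[Si](C(C)C)(C(C)C)C(C)C)[C@H](O)CC1(C)C | intermediate
14 | dimethyl (2-oxopropyl)phosphonate | COP(=O)(OC)CC(C)=O | starting material
15 | (3E)-4-[(1R,2R,3S,4R)-4-hydroxy-2,6,6-trimethyl-3-(triisopropylsilyloxy)cyclohexyl]but-3-en-2-one | CC(=O)/C=C/[C@@H]1[C@@H](C)[C@H](O[Si](C(C)C)(C(C)C)C(C)C)[C@H](O)CC1(C)C | intermediate
16 | vinylmagnesium bromide | C=C[Mg]Br | starting material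
17 | (1E)-1-[(1R,2R,3S,4R)-4-hydroxy-2,6,6-trimethyl-3-(triisopropylsilyloxy)cyclohexyl]-3-methylpenta-1,4-dien-3-ol (carbinol epimers) | C=CC(C)(O)/C=C/[C@@H]1[C@@H](C)[C@H](O[Si](C(C)C)(C(C)C)C(C)C)[C@H](O)CC1(C)C | intermediate
18 | {(2E,4E)-5-[(1R,2R,3S,4R)-4-hydroxy-2,6,6-trimethyl-3-(triisopropylsilyloxy)cyclohexyl]-3-methylpenta-2,4-dien-1-yl}triphenylphosphonium bromide | [Br-].c1ccc(cc1)[P+](c2ccccc2)(c3ccccc3)C/C=C(C)/C=C/[C@@H]4[C@@H](C)[C@H](O[Si](C(C)C)(C(C)C)C(C)C)[C@H](O)CC4(C)C | intermediate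
19 | (2E,4E,6E)-2,7-dimethylocta-2,4,6-trienedial (C10 dialdehyde) | O=C/C(C)=C/C=C/C=C(C)/C=O | starting material
20 | ylide of 18, (2E,4E)-5-[ring]-3-methylpenta-2,4-dienylidene(triphenyl)phosphorane (formed in the flask in step 10) | c1ccc(cc1)P(c2ccccc2)(c3ccccc3)=C/C=C(C)/C=C/[C@@H]4[C@@H](C)[C@H](O[Si](C(C)C)(C(C)C)C(C)C)[C@H](O)CC4(C)C | intermediate
21 | (3R,4S,5R,6R,3'R,4'S,5'R,6'R)-4,4'-bis(triisopropylsilyloxy)-5,6,5',6'-tetrahydro-β,β-carotene-3,3'-diol | CC(/C=C/C=C(C)/C=C/[C@@H]1[C@@H](C)[C@H](O[Si](C(C)C)(C(C)C)C(C)C)[C@H](O)CC1(C)C)=C\C=C\C=C(C)\C=C\C=C(C)\C=C\[C@@H]1[C@@H](C)[C@H](O[Si](C(C)C)(C(C)C)C(C)C)[C@H](O)CC1(C)C | intermediate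
22 | (3R,4S,5R,6R,3'R,4'S,5'R,6'R)-5,6,5',6'-tetrahydro-β,β-carotene-3,3',4,4'-tetrol | CC(/C=C/C=C(C)/C=C/[C@@H]1[C@@H](C)[C@H](O)[C@H](O)CC1(C)C)=C\C=C\C=C(C)\C=C\C=C(C)\C=C\[C@@H]1[C@@H](C)[C@H](O)[C@H](O)CC1(C)C | intermediate
23 | 3,4:3',4'-bis-O-(dibutylstannylene) acetal of 22 (formed in the flask in step 12) | CC(/C=C/C=C(C)/C=C/[C@@H]1[C@@H](C)[C@@H]2O[Sn](CCCC)(CCCC)O[C@@H]2CC1(C)C)=C\C=C\C=C(C)\C=C\C=C(C)\C=C\[C@@H]1[C@@H](C)[C@@H]2O[Sn](CCCC)(CCCC)O[C@@H]2CC1(C)C | intermediate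
24 | (3R,4S,5R,6R,3'R,4'S,5'R,6'R)-3,3'-dihydroxy-5,6,5',6'-tetrahydro-β,β-carotene-4,4'-diyl bis(hydrogen sulfate) | CC(/C=C/C=C(C)/C=C/[C@@H]1[C@@H](C)[C@H](OS(=O)(=O)O)[C@H](O)CC1(C)C)=C\C=C\C=C(C)\C=C\C=C(C)\C=C\[C@@H]1[C@@H](C)[C@H](OS(=O)(=O)O)[C@H](O)CC1(C)C | target

## Step count and risk

Total steps: 12. Longest linear sequence: 11 (steps 1, 3, 4, 5, 6, 7, 8, 9, 10, 11, 12; step 2 is a one-step side branch).

The three steps most likely to fail are 3, 4 and 12.

Step 3 (double cycloaddition). The silyl dienol ether may not survive the Lewis acid, or may react by conjugate addition only, and the facial selectivity rests on the chelate model. The fallback brings the oxygen atoms in after ring formation. Setting out from the appropriate enantiomer of bis-enone 5, the same two-directional cycloaddition is run with commercial (E)-penta-1,3-diene and Me2AlCl (CH2Cl2, −20 °C → rt), the long-established diene partner for β,β-dimethyl enones, to give the C2-symmetric bis(cis-2,6,6-trimethylcyclohex-3-enyl) diketone F1. OsO4 (cat.) with N-methylmorpholine N-oxide then dihydroxylates each ring alkene from the face opposite the cis-disposed C5 methyl and C6 acyl groups to give the bis(cis-diol) diketone F2. TIPSOTf/2,6-lutidine at −78 °C silylates only the equatorial O4, since O3 is axial and syn to the axial C1 methyl. The product is compound 9, where the route is rejoined for the LiAlH4 part of step 5. The sense of induction in step 3 is to be established on the first run.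

Step 4 (Rubottom oxidation). The epoxidation may give C4 epimers, and 8 cannot safely be equilibrated with base because of its α-alkoxy tether ketones. The fallback sets C4 under thermodynamic control. Setting out from 6, LiAlH4 (THF, 0 °C) first reduces the two tether ketones to give the bis-carbinol bis(silyl enol ether) F3. mCPBA/NaHCO3 followed by DBU (CH2Cl2, rt) gives the bis(α-silyloxy ketone) bis-carbinol F4, with the silyloxy group equilibrated to the equatorial position trans to the C5 methyl (the epimer would be syn-axial to the C6 substituent). LiBH(s-Bu)3 (THF, −78 °C) then reduces the ring ketones as in step 5, and the route is rejoined at compound 10.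

Step 12 (regioselective sulfation). The tin-directed sulfation may not be selective enough over four hydroxyls, or the polyene may suffer. The fallback tells O3 and O4 apart with protecting groups. Setting out from 21, Ac2O/DMAP/pyridine acetylates the free 3- and 3'-hydroxyls to give the 3,3'-diacetate 4,4'-bis(silyl ether) F5. Bu4NF buffered with AcOH (to suppress acetyl migration) gives the 3,3'-diacetate 4,4'-diol F6. SO3·pyridine (DMF, 0 °C) gives the 3,3'-diacetate 4,4'-bis(hydrogen sulfate) F7. K2CO3/MeOH removes the acetates, and the same acidic ion exchange returns to the route at compound 24.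

Further compounds
F1 | step 3 | [trans-2,2-dimethyl-1,3-dioxolane-4,5-diyl]bis{[(1S,2S)-2,6,6-trimethylcyclohex-3-en-1-yl]methanone} | O=C([C@H]1[C@@H](C)C=CCC1(C)C)C2OC(C)(C)OC2C(=O)[C@H]3[C@@H](C)C=CCC3(C)C
F2 | step 3 | [trans-2,2-dimethyl-1,3-dioxolane-4,5-diyl]bis{[(1S,2R,3S,4R)-3,4-dihydroxy-2,6,6-trimethylcyclohexyl]methanone} | O=C([C@H]1[C@@H](C)[C@H](O)[C@H](O)CC1(C)C)C2OC(C)(C)OC2C(=O)[C@H]3[C@@H](C)[C@H](O)[C@H](O)CC3(C)C
F3 | step 4 | bis-carbinol of 6: both tether ketones reduced, silyl enol ethers intact (carbinol epimers) | OC([C@H]1[C@@H](C)C=C(O[Si](C(C)C)(C(C)C)C(C)C)CC1(C)C)C2OC(C)(C)OC2C(O)[C@H]3[C@@H](C)C=C(O[Si](C(C)C)(C(C)C)C(C)C)CC3(C)C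
F4 | step 4 | bis-carbinol analogue of 8: ring 4-oxo-3-(triisopropylsilyloxy) groups, tether carbinols (carbinol epimers) | OC([C@H]1[C@@H](C)[C@H](O[Si](C(C)C)(C(C)C)C(C)C)C(=O)CC1(C)C)C2OC(C)(C)OC2C(O)[C@H]3[C@@H](C)[C@H](O[Si](C(C)C)(C(C)C)C(C)C)C(=O)CC3(C)C
F5 | step 12 | 3,3'-di-O-acetyl derivative of 21 | CC(/C=C/C=C(C)/C=C/[C@@H]1[C@@H](C)[C@H](O[Si](C(C)C)(C(C)C)C(C)C)[C@H](OC(C)=O)CC1(C)C)=C\C=C\C=C(C)\C=C\C=C(C)\C=C\[C@@H]1[C@@H](C)[C@H](O[Si](C(C)C)(C(C)C)C(C)C)[C@H](OC(C)=O)CC1(C)C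
F6 | step 12 | 3,3'-di-O-acetyl derivative of tetrol 22 (4,4'-diol free) | CC(/C=C/C=C(C)/C=C/[C@@H]1[C@@H](C)[C@H](O)[C@H](OC(C)=O)CC1(C)C)=C\C=C\C=C(C)\C=C\C=C(C)\C=C\[C@@H]1[C@@H](C)[C@H](O)[C@H](OC(C)=O)CC1(C)C
F7 | step 12 | 3,3'-di-O-acetyl derivative of 24 (4,4'-bis(hydrogen sulfate)) | CC(/C=C/C=C(C)/C=C/[C@@H]1[C@@H](C)[C@H](OS(=O)(=O)O)[C@H](OC(C)=O)CC1(C)C)=C\C=C\C=C(C)\C=C\C=C(C)\C=C\[C@@H]1[C@@H](C)[C@H](OS(=O)(=O)O)[C@H](OC(C)=O)CC1(C)C
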